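The numbers in the tables come from a simulation for an exercise; scatter was added.

Reagent keeps a plain account in the steps proposed. Each part of starting material that reacts, to intermediate A or to intermediate B, takes one part of reagent, and each part of intermediate B that becomes target takes a second, while no other step takes any. So, in fractions of the starting material charged, target plus its isomer equals the surplus, plus free starting material, minus free reagent. For the violet flask that surplus is 10.0 %: the reagent surplus, reagent charged less starting material charged, as a fraction of the starting material charged.

the same everywhere: starting material 0.10 M
- violet: reagent 0.11 M; temperature 70 °C; the very flask that is asked about, followed so far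
- grey: reagent 0.055 M; temperature 55 °C; run made earlier
- flask: reagent 0.110 M; temperature 70 °C; time 8.0 d

| run | time / h | target / % |
|---|---|---|
| violet | 10.0 | 3.6 |
| violet | 30.0 | 5.8 |
| violet | 60.0 | 7.3 |
| violet | 96.0 | 8.4 |
| violet | 120 | 9.2 |
| violet | 144 | 10.2 |
| grey | 3.00 | 0.2 |
| grey | 10.0 | 0.1 |
| grey | 15.0 | 0.3 |
| grey | 30.0 | 0.5 |
| grey | 40.0 | 0.9 |
| grey | 48.0 | 0.9 |

(each reading ± 0.5 percentage points)

- what is taken out of target is counted as made
- the analysis behind the earlier runs scatters by 0.5 percentage points, standard deviation
- steps that have been proposed: starting material + reagent -> intermediate A; starting material + reagent -> intermediate B; intermediate A -> intermediate C; reagent + intermediate B -> target; intermediate C <-> intermediate D; target <-> isomer of the product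
- additions bring no volume worth counting

- target, in percent of the starting material first charged, at 8.0 d
- the remedy with the largest gain of target, or "none" below 2 percentage points (Saturday's / Monday's / Tuesday's / Wednesday's / none)
- target present, with what was taken out counted in, in percent of the starting material first charged, after Saturday's
- target present, with what was taken out counted in, in percent of the starting material first charged, after Monday's

- Saturday's: at 8.0 d raise the temperature by 10 K, then wait 8.0 d
- Monday's: at 8.0 d add reagent, 100 % of the amount charged, then wait 8.0 d
- Tuesday's: at 8.0 d take out 90 % of the target then present, then wait 8.0 d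
- Wednesday's: change nothing and wait 8.0 d more

Two chemists dispute the violet flask. The first trusts the slope: from 96.0 h to 144 h target climbs from 8.4 % to 10.2 % with no bend beyond the scatter, and that straight line reads 12.0 % at 8.0 d and 19.2 % after 8.0 d more, so waiting pays. The second trusts the account: the last reading already stands at the surplus, within a scatter of 0.5 percentage points, and the sum can rise above the surplus only by what free starting material remains. Reagent is then the limiting reagent of the target, and the line must bend.

I side with the account and commit to 10.0 % at 8.0 d. The forecast stands on that side too, saying the curve “points to reagent starvation rather than a stopped reaction”, but it gives 11 %, a little above mine. It names Monday's as best, with 12 % after Saturday's and 35 % after Monday's.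

The flask gives 10.1 % at 8.0 d, and waiting brings 0.5 points, so the account wins. Monday's gains 9.4 points, reaching 19.5 %, against 10.9 % after Saturday's. In the flask at 192 h intermediate B stood at 9.93 %, which with target makes 20.0 %, near Monday's figure. Monday's lifts the surplus to 120 %, far above that target. That is the slope view's ground: after Monday's the surplus stands far above target, so there the account is no near bound, and pace and supply of intermediate B are what remain to ask.

    starting material + reagent → intermediate A (k = 1.70 M⁻¹ h⁻¹, Ea = 64.0 kJ mol⁻¹)
    starting material + reagent → intermediate B (k = 0.470 M⁻¹ h⁻¹, Ea = 64.0 kJ mol⁻¹)
    intermediate A → intermediate C (k = 0.0780 h⁻¹, Ea = 102 kJ mol⁻¹)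
    reagent + intermediate B → target (k = 0.600 M⁻¹ h⁻¹, Ea = 93.0 kJ mol⁻¹)
    intermediate C ⇌ intermediate D (K = 0.310, k = 0.0300 h⁻¹, Ea = 106 kJ mol⁻¹, ΔH = −79.0 kJ mol⁻¹)
    target ⇌ isomer of the product (K = 0.110, k = 0.0340 h⁻¹, Ea = 116 kJ mol⁻¹, ΔH = −15.0 kJ mol⁻¹)
    (constants at 70 °C)

For the flask charged with 0.25 M of starting material the surplus is −56.0 %, so the account keeps that share, sign turned, of starting material free, plus whatever target, isomer and free reagent stand. The computed flask holds 56.8 % of starting material, 0 % of reagent and 0.685 % of target.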